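The turnover, one substrate made into product per free catalyst charged, was the unit I counted in first.

| flask | substrate | partner | free catalyst | time |
|---|---|---|---|---|
| ash | 0.800 M | 2.40 M | 0.0240 M |  |
| larch | 0.480 M | 2.08 M | 0.0240 M |  |
| maple | 0.400 M | 2.40 M | 0.0240 M |  |
| alder | 0.800 M | 2.40 M | 0.0120 M |  |
| cedar | 0.800 M | 2.40 M | 0.0240 M | 50 min |

| run | time / min | [substrate] / M |
|---|---|---|
| ash run | 0.80 | 0.7162 |
| ash run | 1.4 | 0.6603 |
| ash run | 2.3 | 0.5934 |
| ash run | 4.0 | 0.4935 |
| ash run | 6.8 | 0.3867 |
| ash run | 12 | 0.2789 |
| ash run | 20 | 0.2091 |
| larch run | 0.80 | 0.4328 |
| larch run | 1.4 | 0.4047 |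
| larch run | 2.3 | 0.3642 |
| larch run | 4.0 | 0.3070 |
| larch run | 6.8 | 0.2385 |
| larch run | 12 | 0.1784 |
| larch run | 20 | 0.1338 |
| maple run | 0.80 | 0.3571 |
| maple run | 1.4 | 0.3282 |
| maple run | 2.3 | 0.2942 |
| maple run | 4.0 | 0.2448 |
| maple run | 6.8 | 0.1871 |
| maple run | 12 | 0.1336 |
| maple run | 20 | 0.0987 |
| alder run | 0.80 | 0.7572 |
| alder run | 1.4 | 0.7256 |
| alder run | 2.3 | 0.6804 |
| alder run | 4.0 | 0.6234 |
| alder run | 6.8 | 0.5475 |
| alder run | 12 | 0.4645 |
| alder run | 20 | 0.3975 |

(each reading ± 0.002 M)

- Overall: substrate + partner -> product, with free catalyst as catalyst.
- Constant volume, constant temperature.
- A reading of a species includes what of it is bound.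
- An order is taken over about fifteen percent of the charge, up and down.

- how the opening rate goes with [substrate] round the charge of the ash run: the exponent of the rate at two percent of substrate gone to product (one fixed amount of product, the same in the runs compared)
- how the opening rate goes with [partner] round the charge of the ash run: the exponent of the rate at two percent of substrate gone to product
- the larch run starts with 0.320 M less of substrate and of partner than the ash run, and with no product. Compared where both hold the same amount of substrate, once fifteen percent of what the larch run was charged with has turned into product, is the larch run faster, slower or alike (within a tenth)?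
- substrate in the cedar run at 50 min, as a share of the substrate charged

1. By 20 min the ash run had made 24.6 turnovers and the maple run, charged with half the substrate, 12.6. The ash count was twice the maple count, so the same catalyst charge gave these two runs different counts.

2. The logarithm L = ln(S0/S), with S the substrate and S0 its charge, stayed much closer: 1.34 for ash and 1.40 for maple at that time. With partner charged well above substrate, I read the runs as pseudo-first-order in substrate, with an order near one.

3. L slowed as time passed. In the ash run it gained 0.571 from 4.0 min to 12 min, but 0.288 over the equally long span to 20 min. Taking that shrinkage as steady gave a fade constant f = 0.0855 min⁻¹.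

4. Summing the shrinking gains gave the reach B, the value that L climbs towards as the catalyst fades, a pure number equal to the opening first-order rate constant divided by f: B = 1.64 for the ash run.

5. I tested whether one number was enough. The maple readings, treated the same way, gave 1.70, close to the ash reach. The alder run, with half the catalyst, gave 0.875, half the ash reach. So B fell with the catalyst charge, and it shifted by 0.0600 when the substrate charge was halved.

6. The cedar run has the ash charge. By 50 min my fade left hardly any of its catalyst working, so I expected 19.9% of its substrate to remain.

The forecast, holding that “k falls with clock time, not with product”, gave orders 0.97 in substrate and 0.5 in partner, called the larch run faster, and left 20.2% in the cedar run, a little above my figure.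

The flask gave orders 1.0 in substrate and 0.61 in partner, and the larch run came out faster, at 1.5 times the ash rate at the point compared.

    free catalyst + substrate + partner → product + free catalyst (7.800 L² mol⁻² min⁻¹)
    free catalyst → spent catalyst (0.07920 min⁻¹)
    2 partner ⇌ idle reagent dimer, settled at all times (1.290 L mol⁻¹)

The cedar run kept 19.6% of its substrate at 50 min, which is L = 1.63 against my reach of 1.64. The alder run's rate was 0.49 of the ash rate at equal product, so I halved the reach for it, to 0.818. With f unchanged, that put a quarter of the alder charge turned at 5.07 min, and the alder run reached that point at 4.81 min.

(Readings and results were computed with constants of no real substance, noise included.)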